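**Conventions and assumptions**

- Ring A is the butanoyl ring whose bridge carbon lies next to the methoxy group: C1 butanoyl, C2 OH, C3 methyl, C4 OMe, C5 CH2 bridge, C6 OH. Ring B is the central acetyl ring. Ring C is the other butanoyl ring: C1′ CH2 bridge, C2′ OH, C3′ methyl, C4′ OMe, C5′ butanoyl, C6′ OH.
- Ar is the perbenzylated ring B–ring C aryl group 3-acetyl-2,4,6-tris(benzyloxy)-5-{[2,6-bis(benzyloxy)-3-butanoyl-4-methoxy-5-methylphenyl]methyl}phenyl; "Ar-methyl" is Ar–CH2–.
- Assumption: (triisopropylsilyloxy)acetylene 22 is a known, distillable alkynyl silyl ether and is taken as a purchased input.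
- Remark: the target has no stereocentre. The stereocentres of 17, 21, 24 and 26 are racemic and disappear on aromatisation; diones 18 and 20 enolise freely.

## Analysis of the target

Compound 30 is a trimeric acylphloroglucinol: three hexasubstituted benzene rings in a row, joined by two CH2 bridges, with the acetyl ring B in the middle and the two butanoyl rings A and C outside. There is no stereocentre and no fused ring, so the problem is entirely one of regiochemistry: all eighteen ring carbons are substituted, and seven hydroxyl groups must end up free beside two methyl ethers. Rings A and C are regioisomers of one another. In ring A the bridge carbon C5 lies between OMe (C4) and OH (C6) and the butanoyl carbon C1 between two OH groups; in ring C the bridge carbon C1′ lies between two OH groups and the butanoyl carbon C5′ between OMe and OH. The free polyphenol is oxidisable, and methylene links between free phloroglucinol rings exchange partners under acid or base through retro-Friedel–Crafts and quinone methide pathways. The hard points are therefore to place the ring A bridge next to the methoxy group, to single out one oxygen per outer ring as the methyl ether, and to join three different rings without statistical mixtures. The plan rests on the ring A array C2–C3(methyl)–C4(OMe)–C5(CH2): these four carbons are the four carbons of a 3-methoxy-4-methylcyclobutenone carrying the bridge at its C2 (compound 21), and C1 and C6 come from alkyne 22. C4 is thus never a phenol, and C1 emerges as the only unsubstituted carbon.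

## Retrosynthetic reasoning

30 to 29. The five O–benzyl bonds on rings B and C are cut last. Hydrogenolysis is neutral, so the free polyphenol with its exchangeable methylene links is exposed only in the final flask.

29 to 28. The bond between ring A C1 and the butanoyl carbonyl is cut. In 28, C1 is the only C–H on any of the three core rings and sits between two free hydroxyl groups, so electrophilic acylation has one possible site.

28 to 27. The O–Si bond at C6 is cut. Freeing the second phenol makes C1 doubly ortho-activated and unhindered. It is also the point at which the two possible enol ether regioisomers of the four-membered ring converge.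

27 to 21 and 22. This is the key disconnection. The ring A bonds C1–C2 and C5–C6, which tie the two alkyne carbons to the four-carbon unit, are cut, and C2–C3 is recognised as the bond that closes the ring. Cutting here puts the methoxy group on C4 by construction and attaches the bridge to C5 before any aromatic ring exists, so the awkward bridge position needs no aromatic substitution selectivity. The forward reaction must open the four-membered ring of 21, add 22 in one orientation and aromatise.

21 to 20. The enol O–CH3 bond is cut. Dione 20 can enolise towards either flanking carbon, but both enol ethers lead to 28, so the methylation needs no selectivity.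

20 to 13 and 18. The bond between the cyclobutane carbon and the benzylic CH2 is cut as a reductive alkylation of the dione by an aldehyde. This is C-selective and mild, and only the CH2 of 18 can condense, because the methyl-bearing carbon has a single hydrogen.

18 to 17, and 17 to 14 and 15. The four-membered ring comes from the [2+2] addition of ketene 16, made from 14, to alkynyl ether 15. Polarity fixes the orientation, and hydrolysis of the enol ether gives the dione.

13 to 12. Five O–benzyl bonds are cut. Benzylation freezes the ring B–ring C link and masks all phenols before the small ring is attached.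

12 to 7 and 10. The bond between ring B and the bridge CH2 is cut. Compound 7 is a latent ortho-quinone methide (11) and 10 has exactly one nucleophilic ring carbon, so the cross-coupling has no statistical component.

7 back to 1. The C–N bond (reductive amination of 5), the C–acyl bond (5 from 4), the O–methyl bond (4 from 3) and the C–formyl bond (3 from 1) are cut in that order. Formylation of symmetrical 1 gives one product, methylation then finds one unchelated hydroxyl (para to the formyl group), and acylation finds one free carbon. This fixes the ring C pattern, with the future bridge carbon between two hydroxyl groups.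

10 to 8. The C–formyl bond is cut; one formylation of the symmetrical ketone 8 suffices.

## Alternatives that were turned down

Ar′ here is the benzylated ring A–ring B aryl group 3-acetyl-2,4,6-tris(benzyloxy)-5-{[2,4-bis(benzyloxy)-3-butanoyl-6-methoxy-5-methylphenyl]methyl}phenyl.

Alternative 1: Ring C is disconnected between its bridge-bearing carbon and the neighbouring hydroxyl-bearing carbon, back to pyranone A1, which carries the ring A–ring B half on a two-carbon tether.
- Forward key step: alkoxide opens the lactone of A1 to a keto ester. The ketone α-methylene that bears the benzyl group then closes onto the ester in a Claisen-type condensation, and aromatisation gives resorcinol A2.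
- For it: the chemistry is polar and classical throughout, no strained or thermolabile reagent is needed, and the methoxy position is fixed in A1, so no enol ether regioisomer can arise. On these points it is stronger than the chosen route.
- Against it: ring formation needs a hot, strongly basic medium on a substrate with two enolisable aryl ketones. The more acidic methylene of the opened chain (between ketone and enol ether) is deprotonated first and is unproductive, and re-lactonisation competes. Making A1 requires an aldol condensation onto a methylpyranone followed by alkene reduction in the presence of five benzyl ethers, and ring A must still be made and attached classically. The step count is no shorter.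
- In its place the chosen route offers ring formation under neutral thermal conditions with no enolate chemistry, and it neutralises its own regiochemical weakness by convergence at 28.

Alternative 2: Ring B is disconnected into cyclobutenone A3 (carrying the ring A benzyl group) and siloxyalkyne A4 (carrying the ring C benzyl group).
- Forward key step: heating A3 with A4 gives the pentasubstituted ring B phenol A5, which still needs desilylation and acetylation at its free carbon.
- For it: it is the most convergent plan, joining all three rings in one step, and the symmetry of ring B removes any question about where the acetyl group goes. On convergence it is stronger than the chosen route.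
- Against it: both partners are advanced and must be matched one to one in a bimolecular ketene–alkyne addition between two bulky components. A4 has to be made through strongly basic organolithium chemistry, so its butanoyl group is carried as a silyl-protected carbinol and later needs deprotection and oxidation. A3 is a hydrolytically labile silyl enol ether. The late acetylation would be run on a ring B triol whose two methylene links are both acid-labile.
- In its place the chosen route confines the unstable partner to a small reagent (22) that can be used in excess, needs one protecting group type, and carries the ring C ketone at its final oxidation level.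

Alternative 3: Ring C is disconnected into cyclobutenone A6 and methoxyethyne A7.
- Forward key step: the same cascade as in the chosen route, heating A6 with A7, gives phenol A8; the methoxy group is now delivered by the alkyne.
- For it: the step count is about equal, and the classically made half would contain ring A, whose pattern (methyl ether para to the acyl group) is the easiest to reach by selective methylation. On that point it is at least as strong.
- Against it: A6 is one specific silyl enol ether of an unsymmetrical cyclobutanedione. The other regioisomer would give a ring with the bridge next to the methoxy group, which is not ring C, so there is no convergence and the enolisation must be controlled. A7 is a very volatile alkynyl ether that is harder to handle than 22.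
- In its place the chosen route needs no control over the enol ether regiochemistry (both isomers reach 28), and ring C is set by three unambiguous aromatic steps from symmetrical 1.

Key step: step 12

## Route

Step 1
Reactants: 1 2-methylbenzene-1,3,5-triol
Product: 3 2,4,6-trihydroxy-3-methylbenzaldehyde, via aryl iminium chloride 2 (not isolated)
Conditions: POCl3, DMF, EtOAc, 0 °C to rt; then H2O, 60 °C
Reagents that add atoms: N,N-dimethylformamide CN(C)C=O; water O
Why: Vilsmeier–Haack formylation of a phloroglucinol; the two free ring carbons of 1 are equivalent, so one aldehyde should form, and the iminium salt 2 deactivates the ring against a second formylation.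

Step 2
Reactants: 3 2,4,6-trihydroxy-3-methylbenzaldehyde
Product: 4 2,6-dihydroxy-4-methoxy-3-methylbenzaldehyde
Conditions: Me2SO4 (1 equiv), K2CO3, acetone, rt
Reagents that add atoms: dimethyl sulfate COS(=O)(=O)OC
Why: Selective Williamson O-methylation; the 2- and 6-hydroxyl groups are held in hydrogen bonds to the formyl oxygen, so the para hydroxyl is the most acidic and the only unchelated one and should be methylated first.

Step 3
Reactants: 4 2,6-dihydroxy-4-methoxy-3-methylbenzaldehyde
Product: 5 3-butanoyl-2,6-dihydroxy-4-methoxy-5-methylbenzaldehyde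
Conditions: (n-PrCO)2O, BF3·OEt2, 1,4-dioxane, 60 °C; then aq. MeOH, 50 °C
Reagents that add atoms: butanoic anhydride CCCC(=O)OC(=O)CCC
Why: Friedel–Crafts acylation at the single unsubstituted ring carbon, which is ortho or para to all three oxygen donors; a second acyl group enters a monoacylated phloroglucinol readily under these conditions, and the aqueous methanol work-up is meant to return oxygen-bound acyl and boron to free phenol.

Step 4
Reactants: 5 3-butanoyl-2,6-dihydroxy-4-methoxy-5-methylbenzaldehyde
Product: 7 1-{3-[(dimethylamino)methyl]-2,4-dihydroxy-6-methoxy-5-methylphenyl}butan-1-one, via iminium acetate 6 (not isolated)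
Conditions: Me2NH (2 M in THF), NaBH(OAc)3, AcOH, ClCH2CH2Cl, rt
Reagents that add atoms: dimethylamine CNC
Why: Reductive amination; the aldehyde condenses to iminium ion 6, which NaBH(OAc)3 reduces, while the chelated, doubly ortho-substituted butanoyl ketone should be inert to this hydride.

Step 5
Reactants: 8 1-(2,4,6-trihydroxyphenyl)ethan-1-one
Product: 10 3-acetyl-2,4,6-trihydroxybenzaldehyde, via aryl iminium chloride 9 (not isolated)
Conditions: POCl3 (1.1 equiv), DMF, EtOAc, 0 °C to rt; then H2O, 60 °C
Reagents that add atoms: N,N-dimethylformamide CN(C)C=O; water O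
Why: Vilsmeier–Haack formylation; the two free carbons of 8 are equivalent and the first iminium group deactivates the ring, so monoformylation is expected with one equivalent of reagent.

Step 6
Reactants: 7 1-{3-[(dimethylamino)methyl]-2,4-dihydroxy-6-methoxy-5-methylphenyl}butan-1-one; 10 3-acetyl-2,4,6-trihydroxybenzaldehyde
Product: 12 3-acetyl-5-[(3-butanoyl-2,6-dihydroxy-4-methoxy-5-methylphenyl)methyl]-2,4,6-trihydroxybenzaldehyde, via ortho-quinone methide 11 (not isolated)
Conditions: 1,4-dioxane, 100 °C, N2 purge; then 1 M HCl work-up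
Reagents that add atoms: none
Why: Mannich-base alkylation; thermal loss of dimethylamine from the ortho-hydroxybenzylamine gives ortho-quinone methide 11, to which the single ring C–H of the acidic phenol 10 adds in Michael fashion. Ring C has no free carbon and 10 has only one, so the cross-coupled diarylmethane should be the only C-alkylation product.

Step 7
Reactants: 12 3-acetyl-5-[(3-butanoyl-2,6-dihydroxy-4-methoxy-5-methylphenyl)methyl]-2,4,6-trihydroxybenzaldehyde
Product: 13 3-acetyl-2,4,6-tris(benzyloxy)-5-{[2,6-bis(benzyloxy)-3-butanoyl-4-methoxy-5-methylphenyl]methyl}benzaldehyde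
Conditions: BnBr (excess), K2CO3, Bu4NI (cat.), DMF, 60 °C
Reagents that add atoms: benzyl bromide BrCc1ccccc1
Why: Exhaustive Williamson etherification; carbonate in a dipolar aprotic solvent favours O- over C-alkylation of the phenoxides, and excess halide with gentle heating should also etherify the chelated hydroxyl groups.

Step 8
Reactants: 14 propanoyl chloride; 15 ethoxyethyne
Product: 17 racemic 3-ethoxy-4-methylcyclobut-2-en-1-one, via methylketene 16 (not isolated)
Conditions: Et3N, Et2O, 0 °C to rt, slow addition of 14 to excess 15
Reagents that add atoms: none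
Why: Dehydrohalogenation gives ketene 16, which undergoes [2+2] ketene–alkyne cycloaddition; the electrophilic ketene carbonyl carbon bonds to the nucleophilic unsubstituted alkyne carbon, which places ethoxy at C3 and methyl at C4, and the new stereocentre is racemic and irrelevant.

Step 9
Reactants: 17 racemic 3-ethoxy-4-methylcyclobut-2-en-1-one
Product: 18 2-methylcyclobutane-1,3-dione
Conditions: 1 M HCl, THF, 0 °C to rt
Reagents that add atoms: water O
Why: Acid hydrolysis of a vinylogous ester; the dione is strongly acidic, exists largely as its enol and should be used soon after isolation.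

Step 10
Reactants: 13 3-acetyl-2,4,6-tris(benzyloxy)-5-{[2,6-bis(benzyloxy)-3-butanoyl-4-methoxy-5-methylphenyl]methyl}benzaldehyde; 18 2-methylcyclobutane-1,3-dione
Product: 20 2-(Ar-methyl)-4-methylcyclobutane-1,3-dione, via arylidene dione 19 (not isolated)
Conditions: Hantzsch ester (diethyl 2,6-dimethyl-1,4-dihydropyridine-3,5-dicarboxylate), L-proline (20 mol%), CH2Cl2, rt
Reagents that add atoms: none
Why: Three-component reductive alkylation of a cyclic 1,3-dione (Knoevenagel condensation, then conjugate transfer hydrogenation of alkylidene 19), established for five- and six-membered diones and extended here to the four-membered homologue; only the CH2 of 18 can dehydrate to an alkylidene, whereas addition through the methyl-bearing carbon is reversible, and the hindered aryl ketones and benzyl ethers should not react with the dihydropyridine.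

Step 11
Reactants: 20 2-(Ar-methyl)-4-methylcyclobutane-1,3-dione
Product: 21 racemic 3-methoxy-4-methyl-2-(Ar-methyl)cyclobut-2-en-1-one
Conditions: Me3SiCHN2, PhMe/MeOH, 0 °C; chromatography
Reagents that add atoms: (trimethylsilyl)diazomethane C[Si](C)(C)C=[N+]=[N-]
Why: O-Methylation of a vinylogous acid by a diazoalkane; 20 can enolise towards either ring carbon, so the isomeric enol ether is expected beside 21 and is separated (it is not waste, see the fallback), and the C4 stereocentre of 21 is racemic and is erased in step 12.

Step 12
Reactants: 21 racemic 3-methoxy-4-methyl-2-(Ar-methyl)cyclobut-2-en-1-one; 22 (triisopropylsilyloxy)acetylene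
Product: 27 3-methoxy-2-methyl-4-(Ar-methyl)-5-[(triisopropylsilyl)oxy]phenol, via vinylketene 23 (not isolated), via vinylcyclobutenone 24 (not isolated), via dienylketene 25 (not isolated), via cyclohexadienone 26 (not isolated)
Conditions: 22 (2 equiv), PhMe, 120 °C, sealed tube
Reagents that add atoms: none
Why: Danheiser benzannulation of a cyclobutenone with a siloxyalkyne, here with a vinylogous ester as the less common ketene source. Thermal conrotatory four-electron opening of 21 breaks the bond between its carbonyl carbon and C4 and gives vinylketene 23 with the methyl group turned outward. The ketene C=C then adds to 22 in a [2+2] sense, the nucleophilic terminal CH of 22 bonding to the electrophilic ketene carbon (ring A C1–C2) and the oxygen-bearing alkyne carbon to the benzyl-bearing carbon (ring A C5–C6), to give 24. A second, reversible four-electron opening gives dienylketene 25, and only the isomer with the propenyl group cis to the ketene can react on. Ring A is closed by a six-electron disrotatory electrocyclisation that re-forms the C2–C3 bond and gives 26, whose tautomerisation to phenol 27 drives the sequence. No stereocentre survives: the quaternary carbon of 24 and the sp3 carbon of 26 both become aromatic. The one selectivity needed is the orientation of the alkyne, and it follows from the matched polarity of ketene and alkynyl ether; the positions of methyl, methoxy and bridge are fixed by 21 itself. The bulky silyl group should slow the silyl shift of 22 to a silylketene, and the new C2 hydroxyl, flanked by methyl, should be hindered towards acylation by ketene.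

Step 13
Reactants: 27 3-methoxy-2-methyl-4-(Ar-methyl)-5-[(triisopropylsilyl)oxy]phenol
Product: 28 4-(Ar-methyl)-5-methoxy-6-methylbenzene-1,3-diol
Conditions: Bu4NF, AcOH, THF, 0 °C
Reagents that add atoms: none
Why: Fluoride cleavage of an aryl silyl ether, buffered with acetic acid so that the electron-rich resorcinol is not left as an oxidisable phenoxide; benzyl ethers and ketones are inert.

Step 14
Reactants: 28 4-(Ar-methyl)-5-methoxy-6-methylbenzene-1,3-diol
Product: 29 1-[3-(Ar-methyl)-2,6-dihydroxy-4-methoxy-5-methylphenyl]butan-1-one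
Conditions: (n-PrCO)2O, BF3·OEt2, CH2Cl2, -20 °C to rt; then aq. MeOH
Reagents that add atoms: butanoic anhydride CCCC(=O)OC(=O)CCC
Why: Friedel–Crafts acylation at ring A C1, the only C–H on the three core rings, activated by two ortho hydroxyl groups and the para methoxy group; rings B and C are fully substituted and their oxygens are capped, and the low temperature is chosen to spare the benzyl ethers and the methylene links.

Step 15
Reactants: 29 1-[3-(Ar-methyl)-2,6-dihydroxy-4-methoxy-5-methylphenyl]butan-1-one
Product: 30 1-[3-({3-acetyl-5-[(3-butanoyl-2,6-dihydroxy-4-methoxy-5-methylphenyl)methyl]-2,4,6-trihydroxyphenyl}methyl)-2,6-dihydroxy-4-methoxy-5-methylphenyl]butan-1-one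
Conditions: H2 (1 atm), Pd/C, EtOAc/MeOH, rt
Reagents that add atoms: none
Why: Hydrogenolysis of the five benzyl ethers under neutral conditions; hydrogen-bonded ortho-hydroxyaryl ketones and the diarylmethane links should not be reduced at atmospheric pressure and room temperature.

## Compound list

1 | 2-methylbenzene-1,3,5-triol | Cc1c(O)cc(O)cc1O | starting material
2 | (2,4,6-trihydroxy-3-methylbenzylidene)dimethyliminium chloride | C[N+](C)=Cc1c(O)cc(O)c(C)c1O.[Cl-] | intermediate (not isolated)
3 | 2,4,6-trihydroxy-3-methylbenzaldehyde | Cc1c(O)cc(O)c(C=O)c1O | intermediate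
4 | 2,6-dihydroxy-4-methoxy-3-methylbenzaldehyde | COc1cc(O)c(C=O)c(O)c1C | intermediate
5 | 3-butanoyl-2,6-dihydroxy-4-methoxy-5-methylbenzaldehyde | CCCC(=O)c1c(O)c(C=O)c(O)c(C)c1OC | intermediate
6 | (3-butanoyl-2,6-dihydroxy-4-methoxy-5-methylbenzylidene)dimethyliminium acetate | CCCC(=O)c1c(O)c(C=[N+](C)C)c(O)c(C)c1OC.CC(=O)[O-] | intermediate (not isolated)
7 | 1-{3-[(dimethylamino)methyl]-2,4-dihydroxy-6-methoxy-5-methylphenyl}butan-1-one | CCCC(=O)c1c(O)c(CN(C)C)c(O)c(C)c1OC | intermediate
8 | 1-(2,4,6-trihydroxyphenyl)ethan-1-one | CC(=O)c1c(O)cc(O)cc1O | starting material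
9 | (3-acetyl-2,4,6-trihydroxybenzylidene)dimethyliminium chloride | C[N+](C)=Cc1c(O)cc(O)c(C(C)=O)c1O.[Cl-] | intermediate (not isolated)
10 | 3-acetyl-2,4,6-trihydroxybenzaldehyde | CC(=O)c1c(O)cc(O)c(C=O)c1O | intermediate
11 | 4-butanoyl-5-hydroxy-3-methoxy-2-methyl-6-methylidenecyclohexa-2,4-dien-1-one (ring C ortho-quinone methide) | C=C1C(=O)C(C)=C(OC)C(C(=O)CCC)=C1O | intermediate (not isolated)
12 | 3-acetyl-5-[(3-butanoyl-2,6-dihydroxy-4-methoxy-5-methylphenyl)methyl]-2,4,6-trihydroxybenzaldehyde | O=Cc1c(O)c(C(C)=O)c(O)c(Cc2c(O)c(C)c(OC)c(C(=O)CCC)c2O)c1O | intermediate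
13 | 3-acetyl-2,4,6-tris(benzyloxy)-5-{[2,6-bis(benzyloxy)-3-butanoyl-4-methoxy-5-methylphenyl]methyl}benzaldehyde (Ar–CHO) | O=Cc1c(OCc2ccccc2)c(C(C)=O)c(OCc2ccccc2)c(Cc2c(OCc3ccccc3)c(C)c(OC)c(C(=O)CCC)c2OCc2ccccc2)c1OCc1ccccc1 | intermediate
14 | propanoyl chloride | CCC(=O)Cl | starting material
15 | ethoxyethyne | CCOC#C | starting material
16 | methylketene (prop-1-en-1-one) | CC=C=O | intermediate (not isolated)
17 | racemic 3-ethoxy-4-methylcyclobut-2-en-1-one | CCOC1=CC(=O)C1C | intermediate
18 | 2-methylcyclobutane-1,3-dione (largely enolised) | CC1C(=O)CC1=O | intermediate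
19 | 2-(Ar-methylidene)-4-methylcyclobutane-1,3-dione | CC1C(=O)C(=Cc2c(OCc3ccccc3)c(C(C)=O)c(OCc3ccccc3)c(Cc3c(OCc4ccccc4)c(C)c(OC)c(C(=O)CCC)c3OCc3ccccc3)c2OCc2ccccc2)C1=O | intermediate (not isolated)
20 | 2-(Ar-methyl)-4-methylcyclobutane-1,3-dione (enolised, stereolabile) | CC1C(=O)C(Cc2c(OCc3ccccc3)c(C(C)=O)c(OCc3ccccc3)c(Cc3c(OCc4ccccc4)c(C)c(OC)c(C(=O)CCC)c3OCc3ccccc3)c2OCc2ccccc2)C1=O | intermediate
21 | racemic 3-methoxy-4-methyl-2-(Ar-methyl)cyclobut-2-en-1-one | CC1C(=O)C(Cc2c(OCc3ccccc3)c(C(C)=O)c(OCc3ccccc3)c(Cc3c(OCc4ccccc4)c(C)c(OC)c(C(=O)CCC)c3OCc3ccccc3)c2OCc2ccccc2)=C1OC | intermediate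
22 | (triisopropylsilyloxy)acetylene | C#CO[Si](C(C)C)(C(C)C)C(C)C | starting material
23 | (3Z)-3-methoxy-2-(Ar-methyl)penta-1,3-dien-1-one (vinylketene) | C/C=C(\OC)C(Cc2c(OCc3ccccc3)c(C(C)=O)c(OCc3ccccc3)c(Cc3c(OCc4ccccc4)c(C)c(OC)c(C(=O)CCC)c3OCc3ccccc3)c2OCc2ccccc2)=C=O | intermediate (not isolated)
24 | racemic 4-(Ar-methyl)-4-[(1Z)-1-methoxyprop-1-en-1-yl]-3-[(triisopropylsilyl)oxy]cyclobut-2-en-1-one | C/C=C(\OC)C1(Cc2c(OCc3ccccc3)c(C(C)=O)c(OCc3ccccc3)c(Cc3c(OCc4ccccc4)c(C)c(OC)c(C(=O)CCC)c3OCc3ccccc3)c2OCc2ccccc2)C(=O)C=C1O[Si](C(C)C)(C(C)C)C(C)C | intermediate (not isolated)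
25 | (3E,5Z)-5-methoxy-4-(Ar-methyl)-3-[(triisopropylsilyl)oxy]hepta-1,3,5-trien-1-one (dienylketene) | C/C=C(\OC)/C(Cc2c(OCc3ccccc3)c(C(C)=O)c(OCc3ccccc3)c(Cc3c(OCc4ccccc4)c(C)c(OC)c(C(=O)CCC)c3OCc3ccccc3)c2OCc2ccccc2)=C(/O[Si](C(C)C)(C(C)C)C(C)C)C=C=O | intermediate (not isolated)
26 | racemic 5-methoxy-6-methyl-4-(Ar-methyl)-3-[(triisopropylsilyl)oxy]cyclohexa-2,4-dien-1-one | CC1C(=O)C=C(O[Si](C(C)C)(C(C)C)C(C)C)C(Cc2c(OCc3ccccc3)c(C(C)=O)c(OCc3ccccc3)c(Cc3c(OCc4ccccc4)c(C)c(OC)c(C(=O)CCC)c3OCc3ccccc3)c2OCc2ccccc2)=C1OC | intermediate (not isolated)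
27 | 3-methoxy-2-methyl-4-(Ar-methyl)-5-[(triisopropylsilyl)oxy]phenol | Cc1c(O)cc(O[Si](C(C)C)(C(C)C)C(C)C)c(Cc2c(OCc3ccccc3)c(C(C)=O)c(OCc3ccccc3)c(Cc3c(OCc4ccccc4)c(C)c(OC)c(C(=O)CCC)c3OCc3ccccc3)c2OCc2ccccc2)c1OC | intermediate
28 | 4-(Ar-methyl)-5-methoxy-6-methylbenzene-1,3-diol | Cc1c(O)cc(O)c(Cc2c(OCc3ccccc3)c(C(C)=O)c(OCc3ccccc3)c(Cc3c(OCc4ccccc4)c(C)c(OC)c(C(=O)CCC)c3OCc3ccccc3)c2OCc2ccccc2)c1OC | intermediate
29 | 1-[3-(Ar-methyl)-2,6-dihydroxy-4-methoxy-5-methylphenyl]butan-1-one | CCCC(=O)c1c(O)c(C)c(OC)c(Cc2c(OCc3ccccc3)c(C(C)=O)c(OCc3ccccc3)c(Cc3c(OCc4ccccc4)c(C)c(OC)c(C(=O)CCC)c3OCc3ccccc3)c2OCc2ccccc2)c1O | intermediate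
30 | 1-[3-({3-acetyl-5-[(3-butanoyl-2,6-dihydroxy-4-methoxy-5-methylphenyl)methyl]-2,4,6-trihydroxyphenyl}methyl)-2,6-dihydroxy-4-methoxy-5-methylphenyl]butan-1-one | CCCC(=O)c1c(O)c(C)c(OC)c(Cc2c(O)c(Cc3c(O)c(C)c(OC)c(C(=O)CCC)c3O)c(O)c(C(C)=O)c2O)c1O | target

## Step count and least certain steps

Total: 15 steps. Longest linear sequence: 12 steps (steps 1, 2, 3, 4, 6, 7, 10, 11, 12, 13, 14, 15). Step 5 and steps 8 and 9 are side branches.

Step 12 (key step). The donor-stabilised four-membered ring may open only at temperatures at which 22 begins to rearrange by silyl shift and the ketene begins to oligomerise. The product phenol may be acylated by unreacted ketene, and a neighbouring benzyloxy oxygen may intercept the ketene intramolecularly. Fallback: abandon the annulation and join a ready-made ring A through quinone methide chemistry. Setting out from 12, reductive amination as in step 4 would give the ring B–ring C Mannich base F1. Setting out from 1, butanoylation as in step 3 would give 1-(2,4,6-trihydroxy-3-methylphenyl)butan-1-one F2, and methylation of its one unchelated hydroxyl as in step 2 would give 1-(2,6-dihydroxy-4-methoxy-3-methylphenyl)butan-1-one F3, whose single free carbon lies between methoxy and hydroxyl. Heating F1 with F3 in dioxane would lose dimethylamine and alkylate that carbon, coming back to the route at 30. The price is that all phenols are free during the coupling, so methylene exchange between rings is possible.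

Step 10. The small-ring dione may react through its methyl-bearing carbon, in particular by irreversible conjugate addition of a second dione to the alkylidene intermediate, or may decompose before the hindered aldehyde condenses. Fallback: build the four-membered ring on the side chain instead. Setting out from 13, the same condensation and hydride transfer with Meldrum's acid, which has a single acidic carbon, would give 5-(Ar-methyl)-2,2-dimethyl-1,3-dioxane-4,6-dione F4. Heating F4 in wet pyridine would give 3-Ar-propanoic acid F5, and (COCl)2 with catalytic DMF would give 3-Ar-propanoyl chloride F6. Slow addition of F6 to Et3N and commercial 1-ethoxyprop-1-yne would give racemic 3-ethoxy-2-methyl-4-(Ar-methyl)cyclobut-2-en-1-one F7 by ketene–alkyne cycloaddition, and hydrolysis as in step 9 comes back to the route at 20.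

Step 11. Unselective enolisation during methylation may leave 21 as the minor enol ether or make the separation inefficient. Fallback: use the other isomer as it is. Setting out from 20, the co-formed racemic 3-methoxy-2-methyl-4-(Ar-methyl)cyclobut-2-en-1-one F8 would be heated with 22 under the conditions of step 12 to give 2-(Ar-methyl)-3-methoxy-4-methyl-5-[(triisopropylsilyl)oxy]phenol F9, in which hydroxyl and silyloxy have changed places relative to 27. Desilylation as in step 13 removes the difference and comes back to the route at 28.

Step 14. The Lewis acid may strip benzyl ethers ortho to the ketones, ipso protonation of the electron-rich ring A may cleave the ring A–ring B methylene link, or acylation may stop at oxygen. Fallback: bring the acyl carbon in with the alkyne so that no Friedel–Crafts step is needed. Commercial hex-1-yn-3-ol would be silylated (Et3SiCl, imidazole) to triethyl(hex-1-yn-3-yloxy)silane F10. Its lithium acetylide (n-BuLi) would be oxidised with LiOOt-Bu and the alkynolate silylated with i-Pr3SiOTf to give 3-[(triethylsilyl)oxy]-1-[(triisopropylsilyl)oxy]hex-1-yne F11. Setting out from 21, benzannulation with F11 under the conditions of step 12 would give phenol F12, which already carries the four-carbon side chain at C1 as a silyl-protected carbinol. Bu4NF would remove both silyl groups to give triol F13, and MnO2 oxidation of the benzylic alcohol comes back to the route at 29.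

Step 6. The quinone methide may oligomerise through oxygen, the doubly acylated ring B may be too weak a nucleophile, or the liberated amine may tie up the aldehyde of 10. Fallback: couple before formylating. Setting out from 7, heating with an excess of the more nucleophilic 8 would give 1-{3-[(3-acetyl-2,4,6-trihydroxyphenyl)methyl]-2,4-dihydroxy-6-methoxy-5-methylphenyl}butan-1-one F14. Vilsmeier–Haack formylation as in step 5 at its only free ring carbon comes back to the route at 12.

## Further compounds

F1 | step 12 | 1-[3-({3-acetyl-5-[(dimethylamino)methyl]-2,4,6-trihydroxyphenyl}methyl)-2,4-dihydroxy-6-methoxy-5-methylphenyl]butan-1-one | CN(C)Cc1c(O)c(C(C)=O)c(O)c(Cc2c(O)c(C)c(OC)c(C(=O)CCC)c2O)c1O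
F2 | step 12 | 1-(2,4,6-trihydroxy-3-methylphenyl)butan-1-one | CCCC(=O)c1c(O)cc(O)c(C)c1O
F3 | step 12 | 1-(2,6-dihydroxy-4-methoxy-3-methylphenyl)butan-1-one | CCCC(=O)c1c(O)cc(OC)c(C)c1O
F4 | step 10 | 5-(Ar-methyl)-2,2-dimethyl-1,3-dioxane-4,6-dione | CC1(C)OC(=O)C(Cc2c(OCc3ccccc3)c(C(C)=O)c(OCc3ccccc3)c(Cc3c(OCc4ccccc4)c(C)c(OC)c(C(=O)CCC)c3OCc3ccccc3)c2OCc2ccccc2)C(=O)O1
F5 | step 10 | 3-Ar-propanoic acid | OC(=O)CCc1c(OCc2ccccc2)c(C(C)=O)c(OCc2ccccc2)c(Cc2c(OCc3ccccc3)c(C)c(OC)c(C(=O)CCC)c2OCc2ccccc2)c1OCc1ccccc1
F6 | step 10 | 3-Ar-propanoyl chloride | ClC(=O)CCc1c(OCc2ccccc2)c(C(C)=O)c(OCc2ccccc2)c(Cc2c(OCc3ccccc3)c(C)c(OC)c(C(=O)CCC)c2OCc2ccccc2)c1OCc1ccccc1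
F7 | step 10 | racemic 3-ethoxy-2-methyl-4-(Ar-methyl)cyclobut-2-en-1-one | CCOC1=C(C)C(=O)C1Cc2c(OCc3ccccc3)c(C(C)=O)c(OCc3ccccc3)c(Cc3c(OCc4ccccc4)c(C)c(OC)c(C(=O)CCC)c3OCc3ccccc3)c2OCc2ccccc2
F8 | step 11 | racemic 3-methoxy-2-methyl-4-(Ar-methyl)cyclobut-2-en-1-one | COC1=C(C)C(=O)C1Cc2c(OCc3ccccc3)c(C(C)=O)c(OCc3ccccc3)c(Cc3c(OCc4ccccc4)c(C)c(OC)c(C(=O)CCC)c3OCc3ccccc3)c2OCc2ccccc2
F9 | step 11 | 2-(Ar-methyl)-3-methoxy-4-methyl-5-[(triisopropylsilyl)oxy]phenol | Cc1c(O[Si](C(C)C)(C(C)C)C(C)C)cc(O)c(Cc2c(OCc3ccccc3)c(C(C)=O)c(OCc3ccccc3)c(Cc3c(OCc4ccccc4)c(C)c(OC)c(C(=O)CCC)c3OCc3ccccc3)c2OCc2ccccc2)c1OC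
F10 | step 14 | racemic triethyl(hex-1-yn-3-yloxy)silane | CCCC(O[Si](CC)(CC)CC)C#C
F11 | step 14 | racemic 3-[(triethylsilyl)oxy]-1-[(triisopropylsilyl)oxy]hex-1-yne | CCCC(O[Si](CC)(CC)CC)C#CO[Si](C(C)C)(C(C)C)C(C)C
F12 | step 14 | racemic 3-methoxy-2-methyl-4-(Ar-methyl)-6-{1-[(triethylsilyl)oxy]butyl}-5-[(triisopropylsilyl)oxy]phenol | CCCC(O[Si](CC)(CC)CC)c1c(O)c(C)c(OC)c(Cc2c(OCc3ccccc3)c(C(C)=O)c(OCc3ccccc3)c(Cc3c(OCc4ccccc4)c(C)c(OC)c(C(=O)CCC)c3OCc3ccccc3)c2OCc2ccccc2)c1O[Si](C(C)C)(C(C)C)C(C)C
F13 | step 14 | racemic 4-(Ar-methyl)-2-(1-hydroxybutyl)-5-methoxy-6-methylbenzene-1,3-diol | CCCC(O)c1c(O)c(C)c(OC)c(Cc2c(OCc3ccccc3)c(C(C)=O)c(OCc3ccccc3)c(Cc3c(OCc4ccccc4)c(C)c(OC)c(C(=O)CCC)c3OCc3ccccc3)c2OCc2ccccc2)c1O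
F14 | step 6 | 1-{3-[(3-acetyl-2,4,6-trihydroxyphenyl)methyl]-2,4-dihydroxy-6-methoxy-5-methylphenyl}butan-1-one | CC(=O)c1c(O)cc(O)c(Cc2c(O)c(C)c(OC)c(C(=O)CCC)c2O)c1O
A1 | alternative 1 | 6-(2-Ar′-ethyl)-4-methoxy-3-methyl-2H-pyran-2-one | COc1cc(CCc2c(OCc3ccccc3)c(Cc3c(OCc4ccccc4)c(C(=O)CCC)c(OCc4ccccc4)c(C)c3OC)c(OCc3ccccc3)c(C(C)=O)c2OCc2ccccc2)oc(=O)c1C
A2 | alternative 1 | 2-(Ar′-methyl)-5-methoxy-4-methylbenzene-1,3-diol | COc1cc(O)c(Cc2c(OCc3ccccc3)c(Cc3c(OCc4ccccc4)c(C(=O)CCC)c(OCc4ccccc4)c(C)c3OC)c(OCc3ccccc3)c(C(C)=O)c2OCc2ccccc2)c(O)c1C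
A3 | alternative 2 | racemic 4-{[2,4-bis(benzyloxy)-3-butanoyl-6-methoxy-5-methylphenyl]methyl}-3-[(triisopropylsilyl)oxy]cyclobut-2-en-1-one | O=C1C=C(O[Si](C(C)C)(C(C)C)C(C)C)C1Cc1c(OCc2ccccc2)c(C(=O)CCC)c(OCc2ccccc2)c(C)c1OC
A4 | alternative 2 | racemic 3-[2,6-bis(benzyloxy)-4-methoxy-3-methyl-5-{1-[(triethylsilyl)oxy]butyl}phenyl]-1-[(triisopropylsilyl)oxy]prop-1-yne | CCCC(O[Si](CC)(CC)CC)c1c(OC)c(C)c(OCc2ccccc2)c(CC#CO[Si](C(C)C)(C(C)C)C(C)C)c1OCc1ccccc1
A5 | alternative 2 | racemic 2-{[2,6-bis(benzyloxy)-4-methoxy-3-methyl-5-{1-[(triethylsilyl)oxy]butyl}phenyl]methyl}-6-{[2,4-bis(benzyloxy)-3-butanoyl-6-methoxy-5-methylphenyl]methyl}-3,5-bis[(triisopropylsilyl)oxy]phenol | Oc1c(Cc2c(OCc3ccccc3)c(C)c(OC)c(C(CCC)O[Si](CC)(CC)CC)c2OCc2ccccc2)c(O[Si](C(C)C)(C(C)C)C(C)C)cc(O[Si](C(C)C)(C(C)C)C(C)C)c1Cc1c(OCc2ccccc2)c(C(=O)CCC)c(OCc2ccccc2)c(C)c1OC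
A6 | alternative 3 | racemic 2-methyl-4-(Ar′-methyl)-3-[(triisopropylsilyl)oxy]cyclobut-2-en-1-one | CC1=C(O[Si](C(C)C)(C(C)C)C(C)C)C(Cc2c(OCc3ccccc3)c(Cc3c(OCc4ccccc4)c(C(=O)CCC)c(OCc4ccccc4)c(C)c3OC)c(OCc3ccccc3)c(C(C)=O)c2OCc2ccccc2)C1=O
A7 | alternative 3 | methoxyethyne | COC#C
A8 | alternative 3 | 5-methoxy-4-methyl-2-(Ar′-methyl)-3-[(triisopropylsilyl)oxy]phenol | COc1cc(O)c(Cc2c(OCc3ccccc3)c(Cc3c(OCc4ccccc4)c(C(=O)CCC)c(OCc4ccccc4)c(C)c3OC)c(OCc3ccccc3)c(C(C)=O)c2OCc2ccccc2)c(O[Si](C(C)C)(C(C)C)C(C)C)c1C
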